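**Retrosynthetic overview**
1. Feature: in ring O1–C2–C3–C3a–C7a the quaternary allyl carbon C3a is β and the methyl carbon C3 is α to the oxidised C2. This ring is therefore carried as a butenolide (ring A) whose β-carbon C3a accepts a C4 vinyl radical tethered through C7–C7a.
2. End game: the C4=C5(OMe)–C6=O unit comes from a C4–C5 epoxy ketone; C2–aryl and C2–H come from aryllithium addition to the lactone carbonyl followed by silane reduction.
3. Key disconnection C3a–C4: 6-exo vinyl radical closure of the carbocycle (ring B) onto ring A, setting C3a and C3.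
4. Ring A comes from a Dieckmann closure (C3–C3a) of an O-propanoyl (S)-malic acid derivative, then enol triflate/allyl Stille coupling at C3a; the vinyl iodide comes from the side-chain aldehyde by ethynylation and hydrozirconation–iodination.
5. Order of ring formation: ring A (lactone) first, ring B (cyclohexene) second; ring A is then converted to the 2-aryl tetrahydrofuran.

Key step: step 14

Remark: the C6 carbinol (step 11) and later the C4–C5 epoxide are carried as epimer mixtures, since both are erased when the methoxy enone forms. The malic carboxyl that becomes C6 is reduced to a protected alcohol before the Dieckmann closure, because as an ester it would place an acidic CH2 β to the acyloxy group (elimination to a fumarate) and would later have to be reduced beside the lactone.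

Step 1
Reactants: 1 (S)-malic acid
Product: 2 (S)-2-(2,2-dimethyl-5-oxo-1,3-dioxolan-4-yl)acetic acid
Conditions: Me2C(OMe)2, TsOH (cat.), rt
Reagents that add atoms: 2,2-dimethoxypropane, COC(C)(C)OC
Why: Acid-catalysed transketalisation ties the α-hydroxyl and the adjacent carboxyl into the five-membered dioxolanone (preferred over the six-membered alternative), leaving the distal carboxyl free and the stereocentre untouched.

Step 2
Reactants: 2 (S)-2-(2,2-dimethyl-5-oxo-1,3-dioxolan-4-yl)acetic acid
Product: 3 (S)-5-(2-hydroxyethyl)-2,2-dimethyl-1,3-dioxolan-4-one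
Conditions: BH3·SMe2, THF, 0 °C to rt; MeOH quench
Reagents that add atoms: none
Why: Borane reduces the free carboxylic acid (through its acyloxyborane) much faster than the dioxolanone ester carbonyl, a standard chemoselective acid reduction; crude 3 should be silylated at once to forestall lactonisation.

Step 3
Reactants: 3 (S)-5-(2-hydroxyethyl)-2,2-dimethyl-1,3-dioxolan-4-one
Product: 4 (S)-5-[2-(tert-butyldiphenylsilyloxy)ethyl]-2,2-dimethyl-1,3-dioxolan-4-one
Conditions: TBDPSCl, imidazole, CH2Cl2, 0 °C to rt
Reagents that add atoms: tert-butyl(chloro)diphenylsilane, CC(C)(C)[Si](Cl)(c1ccccc1)c1ccccc1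
Why: Imidazole-promoted silylation of the primary alcohol gives an ether robust enough for amide base, triflic anhydride and palladium.

Step 4
Reactants: 4 (S)-5-[2-(tert-butyldiphenylsilyloxy)ethyl]-2,2-dimethyl-1,3-dioxolan-4-one
Product: 5 methyl (S)-4-(tert-butyldiphenylsilyloxy)-2-hydroxybutanoate
Conditions: NaOMe (0.1 equiv), MeOH, 0 °C
Reagents that add atoms: methanol, CO
Why: Methoxide-catalysed transesterification opens the activated dioxolanone with loss of acetone to give the α-hydroxy methyl ester; brief exposure at 0 °C should leave the α-stereocentre and the silyl ether intact.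

Step 5
Reactants: 5 methyl (S)-4-(tert-butyldiphenylsilyloxy)-2-hydroxybutanoate; 6 propanoyl chloride
Product: 7 methyl (S)-4-(tert-butyldiphenylsilyloxy)-2-(propanoyloxy)butanoate
Conditions: pyridine, DMAP (cat.), CH2Cl2, 0 °C
Reagents that add atoms: none
Why: Standard O-acylation of a secondary alcohol by an acid chloride under nucleophilic catalysis; no bond to the stereocentre is broken.

Step 6
Reactants: 7 methyl (S)-4-(tert-butyldiphenylsilyloxy)-2-(propanoyloxy)butanoate
Product: 8 (S)-5-[2-(tert-butyldiphenylsilyloxy)ethyl]-4-hydroxy-3-methylfuran-2(5H)-one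
Conditions: LiN(SiMe3)2 (2.3 equiv), THF, −78 to −20 °C; then 1 M HCl
Reagents that add atoms: none
Why: Dieckmann (intramolecular Claisen) condensation, in which the propanoate enolate attacks the neighbouring methyl ester to close ring A at C3–C3a and deprotonation of the tetronic acid drives the reaction; the side chain offers no acidic CH2 for elimination and the future C7a is not enolised at low temperature.

Step 7
Reactants: 8 (S)-5-[2-(tert-butyldiphenylsilyloxy)ethyl]-4-hydroxy-3-methylfuran-2(5H)-one
Product: 9 (S)-2-[2-(tert-butyldiphenylsilyloxy)ethyl]-4-methyl-5-oxo-2,5-dihydrofuran-3-yl trifluoromethanesulfonate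
Conditions: Tf2O, iPr2NEt, CH2Cl2, −78 °C
Reagents that add atoms: trifluoromethanesulfonic anhydride, O=S(=O)(OS(=O)(=O)C(F)(F)F)C(F)(F)F
Why: O-sulfonylation of the vinylogous acid gives the enol triflate, an activated vinyl electrophile for cross-coupling.

Step 8
Reactants: 9 (S)-2-[2-(tert-butyldiphenylsilyloxy)ethyl]-4-methyl-5-oxo-2,5-dihydrofuran-3-yl trifluoromethanesulfonate; 10 allyltributylstannane
Product: 11 (S)-4-allyl-5-[2-(tert-butyldiphenylsilyloxy)ethyl]-3-methylfuran-2(5H)-one
Conditions: Pd(PPh3)4 (5 mol %), LiCl, THF, 60 °C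
Reagents that add atoms: none
Why: Stille coupling of the electron-poor vinyl triflate (oxidative addition to zerovalent palladium, chloride-assisted allyl transfer from tin, reductive elimination) installs the allyl group on the future C3a without touching C7a.

Step 9
Reactants: 11 (S)-4-allyl-5-[2-(tert-butyldiphenylsilyloxy)ethyl]-3-methylfuran-2(5H)-one
Product: 12 (S)-4-allyl-5-(2-hydroxyethyl)-3-methylfuran-2(5H)-one
Conditions: HF·pyridine, pyridine, THF, 0 °C to rt
Reagents that add atoms: none
Why: Fluoride cleavage of the silyl ether in a buffered acidic medium avoids the bases that could isomerise the skipped diene or trigger oxa-Michael addition to the butenolide.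

Step 10
Reactants: 12 (S)-4-allyl-5-(2-hydroxyethyl)-3-methylfuran-2(5H)-one
Product: 13 (S)-2-(3-allyl-4-methyl-5-oxo-2,5-dihydrofuran-2-yl)acetaldehyde
Conditions: Dess–Martin periodinane, NaHCO3, CH2Cl2, 0 °C to rt
Reagents that add atoms: none
Why: Dess–Martin oxidation gives the aldehyde under near-neutral conditions, which this β-acyloxy aldehyde needs to avoid E1cB loss of the lactone oxygen; it should be used crude.

Step 11
Reactants: 13 (S)-2-(3-allyl-4-methyl-5-oxo-2,5-dihydrofuran-2-yl)acetaldehyde; 14 ethynylmagnesium bromide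
Product: 15 (5S)-4-allyl-5-(2-hydroxybut-3-yn-1-yl)-3-methylfuran-2(5H)-one (both carbinol epimers)
Conditions: THF, −78 °C; aq. NH4Cl
Reagents that add atoms: none
Why: Grignard 1,2-addition to the aldehyde at −78 °C is far faster than attack on the hindered conjugated lactone or enolisation; the new carbinol (C6) forms as both epimers, which is immaterial.

Step 12
Reactants: 15 (5S)-4-allyl-5-(2-hydroxybut-3-yn-1-yl)-3-methylfuran-2(5H)-one
Product: 16 (5S)-4-allyl-5-[2-(tert-butyldimethylsilyloxy)but-3-yn-1-yl]-3-methylfuran-2(5H)-one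
Conditions: TBSOTf, 2,6-lutidine, CH2Cl2, −78 °C
Reagents that add atoms: tert-butyldimethylsilyl trifluoromethanesulfonate, CC(C)(C)[Si](C)(C)OS(=O)(=O)C(F)(F)F
Why: A silyl triflate with a hindered pyridine base silylates the secondary propargylic alcohol quickly without enolising the butenolide.

Step 13
Reactants: 16 (5S)-4-allyl-5-[2-(tert-butyldimethylsilyloxy)but-3-yn-1-yl]-3-methylfuran-2(5H)-one
Product: 18 (5S)-4-allyl-5-[(E)-2-(tert-butyldimethylsilyloxy)-4-iodobut-3-en-1-yl]-3-methylfuran-2(5H)-one, via alkenylzirconocene chloride 17 (not isolated)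
Conditions: Cp2Zr(H)Cl (1.2 equiv), THF, rt; then I2, 0 °C
Reagents that add atoms: iodine, [I][I]
Why: Hydrozirconation adds Zr–H syn across the terminal alkyne with zirconium at the terminus (much faster than at the monosubstituted alkene or the lactone), and iodinolysis of the C–Zr bond with retention gives the (E)-vinyl iodide.

Step 14
Reactants: 18 (5S)-4-allyl-5-[(E)-2-(tert-butyldimethylsilyloxy)-4-iodobut-3-en-1-yl]-3-methylfuran-2(5H)-one
Product: 21 (3R,3aS,7aS)-3a-allyl-6-(tert-butyldimethylsilyloxy)-3-methyl-3a,6,7,7a-tetrahydro-1-benzofuran-2(3H)-one (cis-fused; methyl cis to C4; both C6 epimers), via vinyl radical 19 (not isolated), via lactone C3 radical 20 (not isolated)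
Conditions: Bu3SnH (1.3 equiv), AIBN (0.2 equiv), benzene (5 mM), 80 °C, syringe-pump addition over 6 h
Reagents that add atoms: none
Why: Tributylstannyl radical abstracts iodine from 18; the σ vinyl radical 19 inverts freely, so the E geometry of the iodide does not matter, and it adds through C4 to the lactone-conjugated β-carbon C3a to give the tertiary α-acyl radical 20, which takes hydrogen from the stannane. The closest known reaction type is the 6-exo conjugate cyclisation of vinyl and aryl radicals onto unsaturated esters and lactones under tin hydride. Ring B closes 6-exo-trig, the C3a=C3 bond being exocyclic to the new ring and the C4=C5 alkene ending up inside it. C3a is controlled by C7a, because the three-atom tether C5–C6–C7 can deliver C4 only cis to C7 (cis fusion); C3 is controlled by hydrogen transfer to the convex face of the bicycle, anti to ring B, which leaves the methyl cis to C4. The step needs ring closure to outrun direct reduction and 1,5-hydrogen transfer from C7a–H; low stannane concentration and the electron-poor acceptor held at six-ring distance should secure this, while the allyl group is out of reach (eight-membered closure). If some C3 epimer forms, enolisation and kinetic protonation on the same convex face should correct it.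

Step 15
Reactants: 21 (3R,3aS,7aS)-3a-allyl-6-(tert-butyldimethylsilyloxy)-3-methyl-3a,6,7,7a-tetrahydro-1-benzofuran-2(3H)-one; 22 4-bromo-1,2-dimethoxybenzene
Product: 24 cis-fused 3a-allyl-6-(tert-butyldimethylsilyloxy)-2-(3,4-dimethoxyphenyl)-2-hydroxy-3-methyl-2,3,3a,6,7,7a-hexahydro-1-benzofuran (lactol; C3/C3a/C7a as in 21), via 3,4-dimethoxyphenyllithium 23 (not isolated)
Conditions: 22, n-BuLi, THF, −78 °C; then 21, −78 °C; aq. NH4Cl
Reagents that add atoms: none
Why: Bromine–lithium exchange gives the aryllithium, which adds once to the lactone carbonyl because the lithium hemiketal alkoxide persists at −78 °C; addition should outpace deprotonation at the hindered C3, so the lactol (in equilibrium with its open hydroxy ketone) keeps C3.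

Step 16
Reactants: 24 cis-fused 3a-allyl-6-(tert-butyldimethylsilyloxy)-2-(3,4-dimethoxyphenyl)-2-hydroxy-3-methyl-2,3,3a,6,7,7a-hexahydro-1-benzofuran
Product: 26 cis-fused 3a-allyl-6-(tert-butyldimethylsilyloxy)-2-(3,4-dimethoxyphenyl)-3-methyl-2,3,3a,6,7,7a-hexahydro-1-benzofuran (aryl cis to methyl and to ring B; C2/C3/C3a/C7a as in the target), via aryl oxocarbenium ion 25 (not isolated)
Conditions: Et3SiH, BF3·OEt2, CH2Cl2, −78 °C
Reagents that add atoms: none
Why: Reductive etherification (ionic hydrogenation): the Lewis acid ionises the hemiketal to the dimethoxyphenyl-stabilised oxocarbenium ion, and silane hydride attacks anti to the vicinal C3 methyl and from the convex face, which places the aryl group cis to the methyl (C2 as in the target); the low temperature should spare the allylic silyl ether.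

Step 17
Reactants: 26 cis-fused 3a-allyl-6-(tert-butyldimethylsilyloxy)-2-(3,4-dimethoxyphenyl)-3-methyl-2,3,3a,6,7,7a-hexahydro-1-benzofuran
Product: 27 cis-fused 3a-allyl-2-(3,4-dimethoxyphenyl)-3-methyl-2,3,3a,6,7,7a-hexahydro-1-benzofuran-6-ol (both C6 epimers)
Conditions: Bu4NF, THF, 0 °C to rt
Reagents that add atoms: none
Why: Fluoride desilylation of the secondary silyl ether; the ether framework has no base-sensitive group at this stage.

Step 18
Reactants: 27 cis-fused 3a-allyl-2-(3,4-dimethoxyphenyl)-3-methyl-2,3,3a,6,7,7a-hexahydro-1-benzofuran-6-ol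
Product: 28 4,5-epoxide of 27 (cis-fused 3a-allyl-2-(3,4-dimethoxyphenyl)-4,5-epoxy-3-methyloctahydro-1-benzofuran-6-ol; epoxide syn to the C6 hydroxyl)
Conditions: VO(acac)2 (5 mol %), t-BuOOH, CH2Cl2, 0 °C to rt
Reagents that add atoms: tert-butyl hydroperoxide, CC(C)(C)OO
Why: Vanadium-catalysed hydroxyl-directed epoxidation delivers oxygen only to the allylic-alcohol alkene C4=C5, syn to the C6 hydroxyl, leaving the allyl group and the arene alone; each C6 epimer gives its own epoxide face, and both converge in step 20.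

Step 19
Reactants: 28 4,5-epoxide of 27
Product: 29 cis-fused 3a-allyl-2-(3,4-dimethoxyphenyl)-4,5-epoxy-3-methylhexahydro-1-benzofuran-6(2H)-one (both epoxide faces)
Conditions: Dess–Martin periodinane, NaHCO3, CH2Cl2, rt
Reagents that add atoms: none
Why: Neutral Dess–Martin oxidation of the secondary alcohol gives the α,β-epoxy ketone without opening the epoxide or the β-alkoxy ketone.

Step 20
Reactants: 29 cis-fused 3a-allyl-2-(3,4-dimethoxyphenyl)-4,5-epoxy-3-methylhexahydro-1-benzofuran-6(2H)-one
Product: 31 (2S,3R,3aR,7aS)-3a-allyl-2-(3,4-dimethoxyphenyl)-5-methoxy-3-methyl-3,3a,7,7a-tetrahydro-1-benzofuran-6(2H)-one (target), via hydroxy methoxy ketone 30 (not isolated)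
Conditions: NaOMe, MeOH, 0 °C to 40 °C
Reagents that add atoms: methanol, CO
Why: Classical epoxy ketone to α-alkoxy enone conversion: methoxide opens the epoxide by SN2 attack at C5 (α to the carbonyl and, unlike C4, not neopentyl) and the β-hydroxy ketone dehydrates by E1cB; both epoxide faces converge, and since C3a is quaternary and only the C7–C7a arm can act as acceptor, a reversible opening of the O1–C7a bond can only re-close to the same cis-fused ring.

**Compound list**
1 | (S)-malic acid | O=C(O)C[C@H](O)C(=O)O | starting material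
2 | (S)-2-(2,2-dimethyl-5-oxo-1,3-dioxolan-4-yl)acetic acid | O=C(O)C[C@@H]1OC(C)(C)OC1=O | intermediate
3 | (S)-5-(2-hydroxyethyl)-2,2-dimethyl-1,3-dioxolan-4-one | OCC[C@@H]1OC(C)(C)OC1=O | intermediate
4 | (S)-5-[2-(tert-butyldiphenylsilyloxy)ethyl]-2,2-dimethyl-1,3-dioxolan-4-one | CC(C)(C)[Si](OCC[C@@H]1OC(C)(C)OC1=O)(c1ccccc1)c1ccccc1 | intermediate
5 | methyl (S)-4-(tert-butyldiphenylsilyloxy)-2-hydroxybutanoate | COC(=O)[C@@H](O)CCO[Si](c1ccccc1)(c1ccccc1)C(C)(C)C | intermediate
6 | propanoyl chloride | CCC(=O)Cl | starting material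
7 | methyl (S)-4-(tert-butyldiphenylsilyloxy)-2-(propanoyloxy)butanoate | CCC(=O)O[C@@H](CCO[Si](c1ccccc1)(c1ccccc1)C(C)(C)C)C(=O)OC | intermediate
8 | (S)-5-[2-(tert-butyldiphenylsilyloxy)ethyl]-4-hydroxy-3-methylfuran-2(5H)-one | CC1=C(O)[C@H](CCO[Si](c2ccccc2)(c2ccccc2)C(C)(C)C)OC1=O | intermediate
9 | (S)-2-[2-(tert-butyldiphenylsilyloxy)ethyl]-4-methyl-5-oxo-2,5-dihydrofuran-3-yl trifluoromethanesulfonate | CC1=C(OS(=O)(=O)C(F)(F)F)[C@H](CCO[Si](c2ccccc2)(c2ccccc2)C(C)(C)C)OC1=O | intermediate
10 | allyltributylstannane | C=CC[Sn](CCCC)(CCCC)CCCC | starting material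
11 | (S)-4-allyl-5-[2-(tert-butyldiphenylsilyloxy)ethyl]-3-methylfuran-2(5H)-one | C=CCC1=C(C)C(=O)O[C@H]1CCO[Si](c1ccccc1)(c1ccccc1)C(C)(C)C | intermediate
12 | (S)-4-allyl-5-(2-hydroxyethyl)-3-methylfuran-2(5H)-one | C=CCC1=C(C)C(=O)O[C@H]1CCO | intermediate
13 | (S)-2-(3-allyl-4-methyl-5-oxo-2,5-dihydrofuran-2-yl)acetaldehyde | C=CCC1=C(C)C(=O)O[C@H]1CC=O | intermediate
14 | ethynylmagnesium bromide | C#C[Mg]Br | starting material
15 | (5S)-4-allyl-5-(2-hydroxybut-3-yn-1-yl)-3-methylfuran-2(5H)-one, both carbinol epimers | C=CCC1=C(C)C(=O)O[C@H]1CC(O)C#C | intermediate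
16 | (5S)-4-allyl-5-[2-(tert-butyldimethylsilyloxy)but-3-yn-1-yl]-3-methylfuran-2(5H)-one | C=CCC1=C(C)C(=O)O[C@H]1CC(O[Si](C)(C)C(C)(C)C)C#C | intermediate
17 | (E)-alkenylzirconocene chloride from 16 (cyclopentadienyl rings drawn σ-bonded) | C=CCC1=C(C)C(=O)O[C@H]1CC(O[Si](C)(C)C(C)(C)C)/C=C/[Zr](Cl)(C1C=CC=C1)C1C=CC=C1 | intermediate (not isolated)
18 | (5S)-4-allyl-5-[(E)-2-(tert-butyldimethylsilyloxy)-4-iodobut-3-en-1-yl]-3-methylfuran-2(5H)-one | C=CCC1=C(C)C(=O)O[C@H]1CC(O[Si](C)(C)C(C)(C)C)/C=C/I | intermediate (key-step precursor)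
19 | C4 vinyl radical from 18 | C=CCC1=C(C)C(=O)O[C@H]1CC(O[Si](C)(C)C(C)(C)C)C=[CH] | intermediate (not isolated)
20 | cyclised lactone C3 radical | C=CC[C@@]12C=CC(O[Si](C)(C)C(C)(C)C)C[C@@H]1OC(=O)[C]2C | intermediate (not isolated)
21 | (3R,3aS,7aS)-3a-allyl-6-(tert-butyldimethylsilyloxy)-3-methyl-3a,6,7,7a-tetrahydro-1-benzofuran-2(3H)-one, cis-fused, methyl cis to C4, both C6 epimers | C=CC[C@@]12C=CC(O[Si](C)(C)C(C)(C)C)C[C@@H]1OC(=O)[C@@H]2C | intermediate (key-step product)
22 | 4-bromo-1,2-dimethoxybenzene | COc1ccc(Br)cc1OC | starting material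
23 | 3,4-dimethoxyphenyllithium | [Li]c1ccc(OC)c(OC)c1 | intermediate (not isolated)
24 | cis-fused 3a-allyl-6-(tert-butyldimethylsilyloxy)-2-(3,4-dimethoxyphenyl)-2-hydroxy-3-methyl-2,3,3a,6,7,7a-hexahydro-1-benzofuran (lactol, either anomer, in equilibrium with the open hydroxy ketone) | C=CC[C@@]12C=CC(O[Si](C)(C)C(C)(C)C)C[C@@H]1OC(O)(c1ccc(OC)c(OC)c1)[C@@H]2C | intermediate
25 | 2-(3,4-dimethoxyphenyl) oxocarbenium ion from 24 | C=CC[C@@]12C=CC(O[Si](C)(C)C(C)(C)C)C[C@@H]1[O+]=C(c1ccc(OC)c(OC)c1)[C@@H]2C | intermediate (not isolated)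
26 | cis-fused 3a-allyl-6-(tert-butyldimethylsilyloxy)-2-(3,4-dimethoxyphenyl)-3-methyl-2,3,3a,6,7,7a-hexahydro-1-benzofuran, aryl cis to methyl and to ring B | C=CC[C@@]12C=CC(O[Si](C)(C)C(C)(C)C)C[C@@H]1O[C@H](c1ccc(OC)c(OC)c1)[C@@H]2C | intermediate
27 | cis-fused 3a-allyl-2-(3,4-dimethoxyphenyl)-3-methyl-2,3,3a,6,7,7a-hexahydro-1-benzofuran-6-ol, both C6 epimers | C=CC[C@@]12C=CC(O)C[C@@H]1O[C@H](c1ccc(OC)c(OC)c1)[C@@H]2C | intermediate
28 | cis-fused 3a-allyl-2-(3,4-dimethoxyphenyl)-4,5-epoxy-3-methyloctahydro-1-benzofuran-6-ol, epoxide syn to the hydroxyl | C=CC[C@@]12C3OC3C(O)C[C@@H]1O[C@H](c1ccc(OC)c(OC)c1)[C@@H]2C | intermediate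
29 | cis-fused 3a-allyl-2-(3,4-dimethoxyphenyl)-4,5-epoxy-3-methylhexahydro-1-benzofuran-6(2H)-one, both epoxide faces | C=CC[C@@]12C3OC3C(=O)C[C@@H]1O[C@H](c1ccc(OC)c(OC)c1)[C@@H]2C | intermediate
30 | cis-fused 3a-allyl-2-(3,4-dimethoxyphenyl)-4-hydroxy-5-methoxy-3-methylhexahydro-1-benzofuran-6(2H)-one | C=CC[C@@]12C(O)C(OC)C(=O)C[C@@H]1O[C@H](c1ccc(OC)c(OC)c1)[C@@H]2C | intermediate (not isolated)
31 | (2S,3R,3aR,7aS)-3a-allyl-2-(3,4-dimethoxyphenyl)-5-methoxy-3-methyl-3,3a,7,7a-tetrahydro-1-benzofuran-6(2H)-one | C=CC[C@@]12C=C(OC)C(=O)C[C@@H]1O[C@H](c1ccc(OC)c(OC)c1)[C@@H]2C | target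

Total step count: 20
Longest linear sequence: 20 steps (from 1; 6, 10, 14 and 22 enter as commercial materials)

**Steps most likely to fail**

Step 14. Hydrogen transfer to the vinyl radical, either from the stannane or by 1,5-shift from C7a–H, may outrun closure at the fully substituted C3a. The fallback is a palladium-mediated closure, which has no radical to quench; because a vinylpalladium keeps its geometry, it needs the Z iodide. It sets out from alkyne 16. NIS with AgNO3 (cat.) in acetone should give the iodoalkyne (5S)-4-allyl-5-[2-(tert-butyldimethylsilyloxy)-4-iodobut-3-yn-1-yl]-3-methylfuran-2(5H)-one F1. Diimide semi-reduction (2-nitrobenzenesulfonylhydrazide, Et3N, limited excess so that the allyl group is spared) should give the (Z)-vinyl iodide F2. A 6-exo Heck cyclisation (Pd(OAc)2, PPh3, Ag2CO3, MeCN, 70 °C) places palladium on C3, whose only β-hydrogens are on the methyl group, so β-hydride elimination should give the cis-fused α-methylene lactone F3. Conjugate reduction with [CuH(PPh3)]6 in wet toluene, with protonation of the copper enolate on the convex face, comes back to the route at lactone 21.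

Step 16. Hydride may be delivered to the wrong face of the oxocarbenium ion, or the Lewis acid may open side paths (ionisation of the allylic silyl ether, Prins closure of the cation onto the allyl group). The fallback sets C2 by reagent control and closes the ring by displacement. It sets out from lactol 24 through its open hydroxy ketone form. Reduction with BH3·SMe2 and whichever enantiomer of 2-methyl-CBS-oxazaborolidine gives the (R)-benzylic carbinol should furnish the diol 3a-allyl cyclohexenol bearing the 1-aryl-1-hydroxypropan-2-yl chain F4. Mitsunobu cyclodehydration (PPh3, DIAD, THF), in which the C7a hydroxyl displaces the activated benzylic oxygen with inversion, comes back to the route at ether 26.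

Step 20. Under methoxide, E1cB opening of the O1–C7a bond followed by re-closure onto C4, or retro-aldol cleavage of hydroxy ketone 30, may compete with dehydration. The fallback installs the methoxy group by cross-coupling instead of epoxide opening. It sets out from allylic alcohol 27. Dess–Martin oxidation should give the enone cis-fused 3a-allyl-2-(3,4-dimethoxyphenyl)-3-methyl-3,3a,7,7a-tetrahydro-1-benzofuran-6(2H)-one F5. Johnson α-iodination (I2, pyridine, CH2Cl2) should give the 5-iodo enone F6. Ullmann-type vinyl C–O coupling with methanol (CuI, 3,4,7,8-tetramethyl-1,10-phenanthroline, Cs2CO3, toluene, 80 °C) comes back to the route at target 31.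

**Further compounds**
F1 | step 14 | (5S)-4-allyl-5-[2-(tert-butyldimethylsilyloxy)-4-iodobut-3-yn-1-yl]-3-methylfuran-2(5H)-one | C=CCC1=C(C)C(=O)O[C@H]1CC(O[Si](C)(C)C(C)(C)C)C#CI
F2 | step 14 | (5S)-4-allyl-5-[(Z)-2-(tert-butyldimethylsilyloxy)-4-iodobut-3-en-1-yl]-3-methylfuran-2(5H)-one | C=CCC1=C(C)C(=O)O[C@H]1CC(O[Si](C)(C)C(C)(C)C)/C=C\I
F3 | step 14 | cis-fused 3a-allyl-6-(tert-butyldimethylsilyloxy)-3-methylidene-3a,6,7,7a-tetrahydro-1-benzofuran-2(3H)-one | C=CC[C@@]12C=CC(O[Si](C)(C)C(C)(C)C)C[C@@H]1OC(=O)C2=C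
F4 | step 16 | 6-allyl-4-(tert-butyldimethylsilyloxy)-6-[(1R)-1-(3,4-dimethoxyphenyl)-1-hydroxypropan-2-yl]cyclohex-2... diol drawn as: 2-allyl-2-[1-(3,4-dimethoxyphenyl)-1-hydroxypropan-2-yl]-5-(tert-butyldimethylsilyloxy)cyclohex-3-en-1-ol, (R)-benzylic carbinol, other centres as in 24 | C=CC[C@]1(C=CC(O[Si](C)(C)C(C)(C)C)C[C@@H]1O)[C@@H](C)[C@@H](O)c1ccc(OC)c(OC)c1
F5 | step 20 | cis-fused 3a-allyl-2-(3,4-dimethoxyphenyl)-3-methyl-3,3a,7,7a-tetrahydro-1-benzofuran-6(2H)-one | C=CC[C@@]12C=CC(=O)C[C@@H]1O[C@H](c1ccc(OC)c(OC)c1)[C@@H]2C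
F6 | step 20 | cis-fused 3a-allyl-2-(3,4-dimethoxyphenyl)-5-iodo-3-methyl-3,3a,7,7a-tetrahydro-1-benzofuran-6(2H)-one | C=CC[C@@]12C=C([I])C(=O)C[C@@H]1O[C@H](c1ccc(OC)c(OC)c1)[C@@H]2C
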